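**Retrosynthetic overview**
- The target is traced back through cleavage of the 5-O-methyl group and C3 hydroxylation to 5,7,8,3',4',5'-hexamethoxyflavone.
- The strategic cut is the C2–C1' bond between pyranone ring C and the symmetrical 3,4,5-trimethoxyphenyl ring B. In 5,7,8-trimethoxychromone, C2 carries a hydrogen and is the β-carbon of the O1–C2=C3–C4=O enone, so it can be arylated directly with an arylboronic acid, with no halide or chalcone handle.
- The chromone comes from 2-hydroxy-3,4,6-trimethoxyacetophenone and an amide acetal that supplies C2; the acetophenone comes from 3,4,5-trimethoxyphenol by methylation and acetylation with ortho-demethylation.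
- Ring order: rings A and B are bought as benzenes; ring C is closed on ring A through the O1–C2 bond (step 4); ring B is attached at C2 (step 5); the 3-hydroxyl and the free 5-hydroxyl are revealed last.

Key step: step 5

Remark: dimethyldioxirane is taken as a preformed solution in acetone, so its preparation is not counted as a step; the target is achiral and needs no stereocontrol.

**Route**

Step 1
Reactants: 1 3,4,5-trimethoxyphenol
Product: 2 1,2,3,5-tetramethoxybenzene
Conditions: MeI, K2CO3, acetone, reflux
Reagents that add atoms: iodomethane, CI
Why: Williamson O-methylation of the only acidic site, the phenol, should proceed cleanly by SN2 attack of the phenoxide on iodomethane.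

Step 2
Reactants: 2 1,2,3,5-tetramethoxybenzene
Product: 4 2-hydroxy-3,4,6-trimethoxyacetophenone, via 2,3,4,6-tetramethoxyacetophenone 3 (not isolated)
Conditions: AcCl, AlCl3 (3 equiv), Et2O, 0 °C to rt; ice/aq. HCl work-up
Reagents that add atoms: acetyl chloride, CC(=O)Cl
Why: Friedel–Crafts acylation at one of the two equivalent free positions of the electron-rich arene gives ketone 3, and AlCl3 chelated between the carbonyl and an ortho methoxy should then cleave the ortho methyl ether that is buttressed by a neighbouring methoxy, stopping at the chelated monophenol.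

Step 3
Reactants: 4 2-hydroxy-3,4,6-trimethoxyacetophenone; 5 N,N-dimethylformamide dimethyl acetal
Product: 6 (E)-3-dimethylamino-1-(2-hydroxy-3,4,6-trimethoxyphenyl)prop-2-en-1-one
Conditions: toluene, 100 °C
Reagents that add atoms: N,N-dimethylformamide dimethyl acetal (5), COC(OC)N(C)C
Why: Enaminone condensation of the acidic methyl ketone with the amide acetal, with loss of two methanol, should give the thermodynamically favoured E enaminone while the phenol stays hydrogen-bonded to the ketone.

Step 4
Reactants: 6 (E)-3-dimethylamino-1-(2-hydroxy-3,4,6-trimethoxyphenyl)prop-2-en-1-one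
Product: 7 5,7,8-trimethoxychromone (5,7,8-trimethoxy-4H-chromen-4-one)
Conditions: conc. HCl, CH2Cl2, 40 °C
Reagents that add atoms: none
Why: Acid-mediated intramolecular oxa-Michael addition–elimination, in which the phenol oxygen adds 6-endo to the protonated enaminone β-carbon and dimethylamine is expelled, is the standard chromone closure and forms the O1–C2 bond of ring C.

Step 5
Reactants: 7 5,7,8-trimethoxychromone; 8 3,4,5-trimethoxyphenylboronic acid (2 equiv)
Product: 9 5,7,8,3',4',5'-hexamethoxyflavone
Conditions: Pd(O2CCF3)2 (10 mol %), Cu(OAc)2 (20 mol %), O2 (1 atm), DMSO, 80 °C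
Reagents that add atoms: 3,4,5-trimethoxyphenylboronic acid (8), COc1cc(B(O)O)cc(OC)c1OC
Why: In this oxidative Heck (boron–Heck) reaction the aryl group of 8 transmetalates from boron to divalent palladium and the arylpalladium species adds syn across the C2–C3 double bond of 7 with the aryl at C2, the carbon that is both β to the C4 carbonyl and bonded to O1, leaving palladium on C3 as a palladium enolate. Because the C2–H then lies anti to palladium, the C3-bound species is expected to equilibrate through its oxygen-bound enolate before syn β-hydride elimination restores the C2–C3 double bond; the palladium hydride collapses to zerovalent palladium, which O2 with Cu(OAc)2 returns to divalent palladium, and any flavanone formed by protonation of the enolate should be dehydrogenated through the same enolate under these Pd(O2CCF3)2/DMSO/O2 conditions. The closest known reaction type is the palladium-catalysed oxidative Heck arylation of chromones and other cyclic enones with arylboronic acids. No ring closes and no stereocentre is created. The step needs site selectivity for C2 over C3 and over the electron-rich C6–H of ring A, and this is secured by the polarisation of the O1–C2=C3–C4=O unit, which steers the nucleophilic aryl–palladium bond to C2, whereas C6–H could react only by electrophilic palladation, which should be slow next to transmetalation from the boronic acid. All phenols are methyl ethers, so nothing chelates palladium or is oxidised, and the boronic acid is unhindered at both ortho positions.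

Step 6
Reactants: 9 5,7,8,3',4',5'-hexamethoxyflavone
Product: 11 3-hydroxy-5,7,8,3',4',5'-hexamethoxyflavone, via hexamethoxyflavone 2,3-epoxide 10 (not isolated)
Conditions: dimethyldioxirane (acetone solution), CH2Cl2, 0 °C; then p-TsOH·H2O (cat.), CH2Cl2, rt
Reagents that add atoms: dimethyldioxirane, CC1(C)OO1
Why: Electrophilic epoxidation of the C2–C3 double bond by the neutral dioxirane, possible because the 5-oxygen is methylated, followed by acid-promoted opening at C2 to the O1- and aryl-stabilised cation and loss of the C3 proton, should deliver the flavonol as the enol tautomer (the known flavone-to-flavonol epoxidation–isomerisation sequence).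

Step 7
Reactants: 11 3-hydroxy-5,7,8,3',4',5'-hexamethoxyflavone
Product: 12 3,5-dihydroxy-7,8,3',4',5'-pentamethoxyflavone
Conditions: BCl3 (1 M in CH2Cl2, 3 equiv), CH2Cl2, −78 °C to 0 °C; then aq. HCl
Reagents that add atoms: none
Why: Chelation-controlled Lewis-acid ether cleavage, in which boron bridges the C4 carbonyl and the peri 5-methoxy oxygen in a six-membered chelate and chloride removes the methyl group, should spare the five methoxy groups that have no adjacent carbonyl, and the cold aprotic conditions avoid Wessely–Moser isomerisation to the 5,6,7 pattern.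

**Compound list**
1 | 3,4,5-trimethoxyphenol | COc1cc(O)cc(OC)c1OC | starting material
2 | 1,2,3,5-tetramethoxybenzene | COc1cc(OC)c(OC)c(OC)c1 | intermediate
3 | 2,3,4,6-tetramethoxyacetophenone | CC(=O)c1c(OC)c(OC)c(OC)cc1OC | intermediate (not isolated)
4 | 2-hydroxy-3,4,6-trimethoxyacetophenone | CC(=O)c1c(O)c(OC)c(OC)cc1OC | intermediate
5 | N,N-dimethylformamide dimethyl acetal | COC(OC)N(C)C | starting material
6 | (E)-3-dimethylamino-1-(2-hydroxy-3,4,6-trimethoxyphenyl)prop-2-en-1-one | CN(C)/C=C/C(=O)c1c(O)c(OC)c(OC)cc1OC | intermediate
7 | 5,7,8-trimethoxychromone | COc1cc(OC)c2c(=O)ccoc2c1OC | intermediate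
8 | 3,4,5-trimethoxyphenylboronic acid | COc1cc(B(O)O)cc(OC)c1OC | starting material
9 | 5,7,8,3',4',5'-hexamethoxyflavone | COc1cc(-c2cc(=O)c3c(OC)cc(OC)c(OC)c3o2)cc(OC)c1OC | intermediate
10 | 2,3-epoxy-5,7,8-trimethoxy-2-(3,4,5-trimethoxyphenyl)chroman-4-one (racemic, cis-fused epoxide) | COc1cc(C23OC2C(=O)c4c(OC)cc(OC)c(OC)c4O3)cc(OC)c1OC | intermediate (not isolated)
11 | 3-hydroxy-5,7,8,3',4',5'-hexamethoxyflavone | COc1cc(-c2oc3c(OC)c(OC)cc(OC)c3c(=O)c2O)cc(OC)c1OC | intermediate
12 | 3,5-dihydroxy-7,8,3',4',5'-pentamethoxyflavone | COc1cc(-c2oc3c(OC)c(OC)cc(O)c3c(=O)c2O)cc(OC)c1OC | target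

**Step count**
Total steps: 7. Longest linear sequence: 7 steps (1 to 12).

**Steps most likely to fail**

Step 5. The palladium enolate may be protonated faster than it undergoes β-hydride elimination, so the reaction stalls at the flavanone oxidation level. The electron-rich boronic acid may also be consumed by protodeboronation and oxidative homocoupling before it transfers its aryl group. The fallback sets out from acetophenone 4 and builds ring C with ring B already attached, by the Baker–Venkataraman route. Acylation of the phenol of 4 with 3,4,5-trimethoxybenzoyl chloride in pyridine should give 2-acetyl-3,5,6-trimethoxyphenyl 3,4,5-trimethoxybenzoate F1. KOH in pyridine at 50 °C should move the aroyl group from oxygen to the methyl carbon to give 1-(2-hydroxy-3,4,6-trimethoxyphenyl)-3-(3,4,5-trimethoxyphenyl)propane-1,3-dione F2. Cyclodehydration with catalytic H2SO4 in AcOH at 90 °C closes the pyranone, and the sequence comes back to the route at flavone 9.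

Step 6. Epoxidation of the electron-poor C2–C3 double bond may be slow enough that oxidation of the electron-rich rings competes. The epoxide may also open by ring contraction or hydration and not by the desired isomerisation to the flavonol. The fallback sets out from flavone 9 and installs the oxygen by an anionic sequence. LiN(iPr)2 in THF at −78 °C should deprotonate C3 to give 3-lithio-5,7,8,3',4',5'-hexamethoxyflavone F3. B(OMe)3 should trap it as dimethyl (5,7,8,3',4',5'-hexamethoxyflavon-3-yl)boronate F4. Oxidation of the C–B bond with H2O2 in AcOH gives the flavonol, and the sequence comes back to the route at 11.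

Step 7. The Lewis acid may be held by the 3-hydroxy-4-keto chelate so that cleavage at O5 stalls, and the excess then needed may also cleave the 4'-methoxy flanked by two methoxys or the 8-methoxy. The fallback sets out from flavone 9, cleaves the 5-methyl ether while only one chelating site is present, and ends with a neutral hydrogenolysis.
- BCl3 (1.2 equiv) in CH2Cl2 at −78 °C to 0 °C should give 5-hydroxy-7,8,3',4',5'-pentamethoxyflavone F5.
- BnBr and K2CO3 in DMF should give 5-benzyloxy-7,8,3',4',5'-pentamethoxyflavone F6.
- Dimethyldioxirane should give 5-benzyloxy-2,3-epoxy-7,8-dimethoxy-2-(3,4,5-trimethoxyphenyl)chroman-4-one F7, which is not isolated and with catalytic p-TsOH·H2O should isomerise to 5-benzyloxy-3-hydroxy-7,8,3',4',5'-pentamethoxyflavone F8.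
- H2 over Pd/C in EtOAc/MeOH removes the benzyl group, and the sequence comes back to the route at target 12.

**Further compounds**
F1 | step 5 | 2-acetyl-3,5,6-trimethoxyphenyl 3,4,5-trimethoxybenzoate | CC(=O)c1c(OC(=O)c2cc(OC)c(OC)c(OC)c2)c(OC)c(OC)cc1OC
F2 | step 5 | 1-(2-hydroxy-3,4,6-trimethoxyphenyl)-3-(3,4,5-trimethoxyphenyl)propane-1,3-dione | COc1cc(C(=O)CC(=O)c2c(O)c(OC)c(OC)cc2OC)cc(OC)c1OC
F3 | step 6 | 3-lithio-5,7,8,3',4',5'-hexamethoxyflavone | [Li]c1c(-c2cc(OC)c(OC)c(OC)c2)oc2c(OC)c(OC)cc(OC)c2c1=O
F4 | step 6 | dimethyl (5,7,8,3',4',5'-hexamethoxyflavon-3-yl)boronate | COB(OC)c1c(-c2cc(OC)c(OC)c(OC)c2)oc2c(OC)c(OC)cc(OC)c2c1=O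
F5 | step 7 | 5-hydroxy-7,8,3',4',5'-pentamethoxyflavone | COc1cc(-c2cc(=O)c3c(O)cc(OC)c(OC)c3o2)cc(OC)c1OC
F6 | step 7 | 5-benzyloxy-7,8,3',4',5'-pentamethoxyflavone | COc1cc(-c2cc(=O)c3c(OCc4ccccc4)cc(OC)c(OC)c3o2)cc(OC)c1OC
F7 | step 7 | 5-benzyloxy-2,3-epoxy-7,8-dimethoxy-2-(3,4,5-trimethoxyphenyl)chroman-4-one (racemic, cis-fused epoxide) | COc1cc(C23OC2C(=O)c4c(OCc5ccccc5)cc(OC)c(OC)c4O3)cc(OC)c1OC
F8 | step 7 | 5-benzyloxy-3-hydroxy-7,8,3',4',5'-pentamethoxyflavone | COc1cc(-c2oc3c(OC)c(OC)cc(OCc4ccccc4)c3c(=O)c2O)cc(OC)c1OC
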